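**Strategy.** The carbocycle of the chromenedione core (C-4a, C-5, C-6, C-7, C-8, C-8a; enol carbon C-5, quaternary C-6, ring ketone C-7) is a 1,3,5-trioxygenated ring. It is cut at C-6–C-7 and C-4a–C-5. C-5/C-6 become the carbonyl and α-carbon of a γ-lactone; C-7/C-8/C-8a/C-4a come from a dihydropyranon-6-ylacetyl chloride. One operation C-acylates the lactone enolate anti to a menthyloxy acetal group (setting C-6), closes the ring by vinylogous Dieckmann attack of the pyranone α-carbon on the lactone carbonyl, and unmasks the aldehyde that becomes the prenyl group. The cyclobutane comes from (−)-verbenone; the phenylpropanoic acid arm is added last.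

Key step: step 13

Remark 1: the β-triketone core is written throughout in the enol tautomer of the target (chromene numbering O-1, C-2, C-3, C-4, C-4a, C-5 to C-8, C-8a). Aldehydes 20 and 23 are written open-chain although they may rest as cyclic hemiacetals with a neighbouring enol oxygen.
Remark 2: (5R)-5-(l-menthyloxy)furan-2(5H)-one 6 is taken as a purchasable chiral building block (otherwise two steps from furfural and l-menthol).

**Cyclobutane fragment**

Step 1
Reactants: 1 (1S,5S)-(−)-verbenone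
Product: 2 (1S,3R)-3-acetyl-2,2-dimethylcyclobutane-1-carboxylic acid
Conditions: RuCl3 (cat.), NaIO4, CCl4/MeCN/H2O, rt
Reagents that add atoms: sodium periodate, [Na+].[O-]I(=O)(=O)=O; water, O
Why: Ruthenium-catalysed periodate cleavage of the enone C=C and of the resulting α-keto acid removes one carbon as CO2 and leaves the cis-1,3 ring stereocentres, fixed by the former bicycle, untouched.

Step 2
Reactants: 2 (1S,3R)-3-acetyl-2,2-dimethylcyclobutane-1-carboxylic acid
Product: 3 (1S,3S)-2,2-dimethyl-3-(prop-1-en-2-yl)cyclobutane-1-carboxylic acid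
Conditions: Ph3PCH3Br, KN(SiMe3)2 (3 equiv each), THF, 0 °C to rt; then aq. HCl
Reagents that add atoms: methyltriphenylphosphonium bromide, C[P+](c1ccccc1)(c1ccccc1)c1ccccc1.[Br-]
Why: Wittig methylenation of the methyl ketone on the carboxylate salt should be faster than enolisation at the ring carbon at low temperature, so the cis ring relationship is kept.

Step 3
Reactants: 3 (1S,3S)-2,2-dimethyl-3-(prop-1-en-2-yl)cyclobutane-1-carboxylic acid
Product: 4 [(1S,3S)-2,2-dimethyl-3-(prop-1-en-2-yl)cyclobutyl]methanol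
Conditions: LiAlH4, THF, 0 °C to rt
Reagents that add atoms: none
Why: Hydride reduction of the carboxylic acid to the primary alcohol, to which the isolated 1,1-disubstituted alkene is inert.

Step 4
Reactants: 4 [(1S,3S)-2,2-dimethyl-3-(prop-1-en-2-yl)cyclobutyl]methanol
Product: 5 (1S,3S)-1-(iodomethyl)-2,2-dimethyl-3-(prop-1-en-2-yl)cyclobutane
Conditions: I2, PPh3, imidazole, CH2Cl2, 0 °C to rt
Reagents that add atoms: iodine, II
Why: Appel-type iodination proceeds by SN2 displacement of the oxyphosphonium group, so no cyclobutylcarbinyl cation forms and the ring cannot expand.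

**Lactone fragment**

Step 5
Reactants: 6 (5R)-5-{[(1R,2S,5R)-5-methyl-2-(propan-2-yl)cyclohexyl]oxy}furan-2(5H)-one
Product: 7 (5R)-5-{[(1R,2S,5R)-5-methyl-2-(propan-2-yl)cyclohexyl]oxy}oxolan-2-one
Conditions: H2 (1 atm), Pd/C, EtOAc, rt
Reagents that add atoms: none
Why: Heterogeneous catalytic hydrogenation saturates the butenolide C=C without touching the acetal stereocentre.

Step 6
Reactants: 7 (5R)-5-(menthyloxy)oxolan-2-one; 5 (1S,3S)-1-(iodomethyl)-2,2-dimethyl-3-(prop-1-en-2-yl)cyclobutane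
Product: 8 (3S,5R)-3-{[(1R,3S)-2,2-dimethyl-3-(prop-1-en-2-yl)cyclobutyl]methyl}-5-{[(1R,2S,5R)-5-methyl-2-(propan-2-yl)cyclohexyl]oxy}oxolan-2-one
Conditions: LiN(iPr)2, THF, −78 °C; then 5, HMPA, −78 to −20 °C
Reagents that add atoms: none
Why: SN2 alkylation of the lithium lactone enolate by the primary iodide should occur anti to the menthyloxy group (trans product), and the C-3 configuration is in any case erased when this centre is enolised again in step 13.

**Pyranone fragment**

Step 7
Reactants: 9 methyl (3R)-3-hydroxybutanoate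
Product: 10 methyl (2R,3R)-3-hydroxy-2-methylbutanoate
Conditions: LiN(iPr)2 (2.2 equiv), THF, −78 to −20 °C; MeI, HMPA
Reagents that add atoms: iodomethane, CI
Why: Fráter–Seebach alkylation, in which the lithium-chelated alkoxide enolate is methylated on the face opposite the C-3 methyl group to give the anti (2R,3R) product.

Step 8
Reactants: 10 methyl (2R,3R)-3-hydroxy-2-methylbutanoate
Product: 11 methyl (2R,3R)-3-[(tert-butyldimethylsilyl)oxy]-2-methylbutanoate
Conditions: TBSCl, imidazole, DMF, rt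
Reagents that add atoms: tert-butyldimethylsilyl chloride, CC(C)(C)[Si](C)(C)Cl
Why: Silylation of the secondary alcohol prevents retro-aldol cleavage and alkoxide interference in the Claisen step that follows.

Step 9
Reactants: 11 methyl (2R,3R)-3-[(tert-butyldimethylsilyl)oxy]-2-methylbutanoate; 12 tert-butyl 3-oxobutanoate
Product: 13 tert-butyl (6R,7R)-7-[(tert-butyldimethylsilyl)oxy]-6-methyl-3,5-dioxooctanoate
Conditions: 12 (2.5 equiv), NaH, THF, 0 °C; n-BuLi, 0 °C; then 11, 0 °C to rt; aq. NH4Cl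
Reagents that add atoms: none
Why: Claisen-type γ-acylation of the acetoacetate dianion by the ester (Huckin–Weiler), the product resting as a polyanion so that the α-stereocentre next to the new ketone is not deprotonated.

Step 10
Reactants: 13 tert-butyl (6R,7R)-7-[(tert-butyldimethylsilyl)oxy]-6-methyl-3,5-dioxooctanoate
Product: 15 tert-butyl 2-[(2R,3R)-2,3-dimethyl-4-oxo-3,4-dihydro-2H-pyran-6-yl]acetate, via hydroxy diketo ester 14 (not isolated)
Conditions: 48% aq. HF, MeCN, 0 °C to rt
Reagents that add atoms: none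
Why: Desilylation followed by acid-catalysed cyclodehydration of the δ-hydroxy-β-diketone (hemiketal formation at the C-3 ketone, then loss of water into conjugation with the C-5 ketone) gives the dihydropyranone with both stereocentres carried over in the more stable trans arrangement.

Step 11
Reactants: 15 tert-butyl 2-[(2R,3R)-2,3-dimethyl-4-oxo-3,4-dihydro-2H-pyran-6-yl]acetate
Product: 16 2-[(2R,3R)-2,3-dimethyl-4-oxo-3,4-dihydro-2H-pyran-6-yl]acetic acid
Conditions: TFA, CH2Cl2, 0 °C to rt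
Reagents that add atoms: none
Why: Acidolysis of the tert-butyl ester frees the acid without base, which could open the dihydropyranone by retro-oxa-Michael reaction.

Step 12
Reactants: 16 2-[(2R,3R)-2,3-dimethyl-4-oxo-3,4-dihydro-2H-pyran-6-yl]acetic acid
Product: 17 2-[(2R,3R)-2,3-dimethyl-4-oxo-3,4-dihydro-2H-pyran-6-yl]acetyl chloride
Conditions: 1-chloro-N,N,2-trimethylprop-1-en-1-amine, CH2Cl2, 0 °C; used crude
Reagents that add atoms: 1-chloro-N,N,2-trimethylprop-1-en-1-amine, CC(C)=C(Cl)N(C)C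
Why: The Ghosez chloroenamine converts the acid into the acid chloride under neutral conditions that spare the acid-sensitive vinylogous ester.

**Union and endgame**

Step 13
Reactants: 8 (3S,5R)-3-(cyclobutylmethyl)-5-(menthyloxy)oxolan-2-one; 17 2-[(2R,3R)-2,3-dimethyl-4-oxo-3,4-dihydro-2H-pyran-6-yl]acetyl chloride
Product: 20 2-[(2R,3R,6S)-6-{[(1R,3S)-2,2-dimethyl-3-(prop-1-en-2-yl)cyclobutyl]methyl}-5-hydroxy-2,3-dimethyl-4,7-dioxo-3,4,6,7-tetrahydro-2H-chromen-6-yl]acetaldehyde, via C-acylated lactone 18 (not isolated), via menthyl hemiacetal 19 (not isolated)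
Conditions: LiN(SiMe3)2 (1.1 equiv), THF, −78 °C; 17, −78 °C; LiN(SiMe3)2 (1.5 equiv), −78 to 0 °C; then 1 M HCl, THF/H2O, rt
Reagents that add atoms: none
Why: The lithium enolate of 8 is C-acylated by 17 (directly or through the derived ketene) to give 18; further amide base removes the CH2 proton between the new ketone and the pyranone, and the vinylogous enolate attacks the lactone carbonyl through the pyranone α-carbon, opening the lactone to the stabilised triketone enolate and hemiacetal 19, which collapses to the aldehyde and menthol on acidic work-up. The closest known reaction type is the tandem Claisen acylation–Dieckmann condensation of diketene annulations of ester enolates, a formal [4+2] ring synthesis. The carbocycle closes by 6-exo-trig attack on the lactone carbonyl, whereas attack through the CH2-derived carbon would need a four-membered ring. The quaternary centre is set in the acylation, the acyl donor approaching the enolate face anti to the pseudoaxial C-5 menthyloxy group (1,3-induction as in alkylations of γ-substituted butyrolactone enolates), which corresponds to 6S in 20 and to 6R once the aldehyde arm has become prenyl. The step needs C- over O-acylation (lithium counter-ion in THF without polar cosolvent) and no retro-Claisen cleavage (non-nucleophilic amide base, product sequestered as its enolate); the position of the pyran oxygen is secured because the pyranone ring is preformed.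

Step 14
Reactants: 20 2-[(2R,3R,6S)-6-(cyclobutylmethyl)-5-hydroxy-2,3-dimethyl-4,7-dioxo-3,4,6,7-tetrahydro-2H-chromen-6-yl]acetaldehyde
Product: 21 (2R,3R,6R)-6-{[(1R,3S)-2,2-dimethyl-3-(prop-1-en-2-yl)cyclobutyl]methyl}-5-hydroxy-2,3-dimethyl-6-(3-methylbut-2-en-1-yl)-2,3-dihydro-4H-chromene-4,7(6H)-dione
Conditions: iPrPPh3I, n-BuLi (3.5 equiv each), THF, 0 °C; then 20, −78 °C to rt; dilute HCl work-up
Reagents that add atoms: isopropyltriphenylphosphonium iodide, CC(C)[P+](c1ccccc1)(c1ccccc1)c1ccccc1.[I-]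
Why: Wittig olefination with the non-stabilised isopropylidene ylide converts the aldehyde into the prenyl group, the first equivalent of ylide turning the acidic triketone into its unreactive enolate and opening any lactol form.

Step 15
Reactants: 21 (2R,3R,6R)-6-(cyclobutylmethyl)-5-hydroxy-2,3-dimethyl-6-prenyl-2,3-dihydro-4H-chromene-4,7(6H)-dione; 22 (E)-cinnamaldehyde
Product: 23 (3S)-3-[(2R,3R,6R)-6-{[(1R,3S)-2,2-dimethyl-3-(prop-1-en-2-yl)cyclobutyl]methyl}-5-hydroxy-2,3-dimethyl-6-(3-methylbut-2-en-1-yl)-4,7-dioxo-3,4,6,7-tetrahydro-2H-chromen-8-yl]-3-phenylpropanal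
Conditions: 22 (1.5 equiv), (S)-2-[diphenyl(trimethylsilyloxy)methyl]pyrrolidine (20 mol%), CH2Cl2, rt
Reagents that add atoms: none
Why: Iminium-catalysed Michael addition of a cyclic 1,3-dicarbonyl-type carbon acid to an enal, in which C-8 (the only free nucleophilic carbon of 21) adds to the Si face of the β-carbon of the E-iminium ion left open by the diphenyl(silyloxy)methyl group of the (S)-catalyst, giving the S benzylic centre under catalyst control.

Step 16
Reactants: 23 (3S)-3-(chromen-8-yl)-3-phenylpropanal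
Product: 24 (3S)-3-[(2R,3R,6R)-6-{[(1R,3S)-2,2-dimethyl-3-(prop-1-en-2-yl)cyclobutyl]methyl}-5-hydroxy-2,3-dimethyl-6-(3-methylbut-2-en-1-yl)-4,7-dioxo-3,4,6,7-tetrahydro-2H-chromen-8-yl]-3-phenylpropanoic acid
Conditions: NaClO2, NaH2PO4, 2-methylbut-2-ene (large excess), t-BuOH/H2O, 0 °C to rt
Reagents that add atoms: sodium chlorite, [Na+].[O-]Cl=O
Why: Pinnick oxidation takes the aldehyde (in equilibrium with its lactol) to the carboxylic acid without touching the stereocentres, the alkene scavenger intercepting hypochlorite before it reaches the prenyl, isopropenyl and enol groups.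

**Compound list**

1 | (1S,5S)-(−)-verbenone, (1S,5S)-4,6,6-trimethylbicyclo[3.1.1]hept-3-en-2-one | O=C1C=C(C)[C@@H]2C[C@H]1C2(C)C | starting material
2 | (1S,3R)-3-acetyl-2,2-dimethylcyclobutane-1-carboxylic acid (cis-pinononic acid) | CC(=O)[C@@H]1C[C@H](C(=O)O)C1(C)C | intermediate
3 | (1S,3S)-2,2-dimethyl-3-(prop-1-en-2-yl)cyclobutane-1-carboxylic acid (cis) | C=C(C)[C@@H]1C[C@H](C(=O)O)C1(C)C | intermediate
4 | [(1S,3S)-2,2-dimethyl-3-(prop-1-en-2-yl)cyclobutyl]methanol | C=C(C)[C@@H]1C[C@H](CO)C1(C)C | intermediate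
5 | (1S,3S)-1-(iodomethyl)-2,2-dimethyl-3-(prop-1-en-2-yl)cyclobutane | C=C(C)[C@@H]1C[C@H](CI)C1(C)C | intermediate
6 | (5R)-5-{[(1R,2S,5R)-5-methyl-2-(propan-2-yl)cyclohexyl]oxy}furan-2(5H)-one | CC(C)[C@@H]1CC[C@@H](C)C[C@H]1O[C@H]1C=CC(=O)O1 | starting material
7 | (5R)-5-{[(1R,2S,5R)-5-methyl-2-(propan-2-yl)cyclohexyl]oxy}oxolan-2-one | CC(C)[C@@H]1CC[C@@H](C)C[C@H]1O[C@H]1CCC(=O)O1 | intermediate
8 | (3S,5R)-3-{[(1R,3S)-2,2-dimethyl-3-(prop-1-en-2-yl)cyclobutyl]methyl}-5-{[(1R,2S,5R)-5-methyl-2-(propan-2-yl)cyclohexyl]oxy}oxolan-2-one | CC(C)[C@@H]1CC[C@@H](C)C[C@H]1O[C@H]1C[C@H](C[C@H]2C[C@@H](C(C)=C)C2(C)C)C(=O)O1 | intermediate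
9 | methyl (3R)-3-hydroxybutanoate | C[C@@H](O)CC(=O)OC | starting material
10 | methyl (2R,3R)-3-hydroxy-2-methylbutanoate | C[C@@H](O)[C@@H](C)C(=O)OC | intermediate
11 | methyl (2R,3R)-3-[(tert-butyldimethylsilyl)oxy]-2-methylbutanoate | C[C@@H](O[Si](C)(C)C(C)(C)C)[C@@H](C)C(=O)OC | intermediate
12 | tert-butyl 3-oxobutanoate | CC(=O)CC(=O)OC(C)(C)C | starting material
13 | tert-butyl (6R,7R)-7-[(tert-butyldimethylsilyl)oxy]-6-methyl-3,5-dioxooctanoate | C[C@@H](O[Si](C)(C)C(C)(C)C)[C@@H](C)C(=O)CC(=O)CC(=O)OC(C)(C)C | intermediate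
14 | tert-butyl (6R,7R)-7-hydroxy-6-methyl-3,5-dioxooctanoate | C[C@@H](O)[C@@H](C)C(=O)CC(=O)CC(=O)OC(C)(C)C | intermediate
15 | tert-butyl 2-[(2R,3R)-2,3-dimethyl-4-oxo-3,4-dihydro-2H-pyran-6-yl]acetate | CC(C)(C)OC(=O)CC1=CC(=O)[C@H](C)[C@@H](C)O1 | intermediate
16 | 2-[(2R,3R)-2,3-dimethyl-4-oxo-3,4-dihydro-2H-pyran-6-yl]acetic acid | OC(=O)CC1=CC(=O)[C@H](C)[C@@H](C)O1 | intermediate
17 | 2-[(2R,3R)-2,3-dimethyl-4-oxo-3,4-dihydro-2H-pyran-6-yl]acetyl chloride | ClC(=O)CC1=CC(=O)[C@H](C)[C@@H](C)O1 | intermediate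
18 | (3R,5R)-3-{[(1R,3S)-2,2-dimethyl-3-(prop-1-en-2-yl)cyclobutyl]methyl}-3-{[(2R,3R)-2,3-dimethyl-4-oxo-3,4-dihydro-2H-pyran-6-yl]acetyl}-5-{[(1R,2S,5R)-5-methyl-2-(propan-2-yl)cyclohexyl]oxy}oxolan-2-one | CC(C)[C@@H]1CC[C@@H](C)C[C@H]1O[C@H]1C[C@](C[C@H]2C[C@@H](C(C)=C)C2(C)C)(C(=O)CC2=CC(=O)[C@H](C)[C@@H](C)O2)C(=O)O1 | intermediate
19 | (1R,2S,5R)-menthyl hemiacetal of aldehyde 20 (ring-closed triketone, side chain CH2CH(OH)O-menthyl) | C=C(C)[C@@H]1C[C@H](C[C@@]2(C[C@@H](O)O[C@@H]3C[C@H](C)CC[C@H]3C(C)C)C(=O)C=C3O[C@H](C)[C@@H](C)C(=O)C3=C2O)C1(C)C | intermediate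
20 | 2-[(2R,3R,6S)-6-{[(1R,3S)-2,2-dimethyl-3-(prop-1-en-2-yl)cyclobutyl]methyl}-5-hydroxy-2,3-dimethyl-4,7-dioxo-3,4,6,7-tetrahydro-2H-chromen-6-yl]acetaldehyde | C=C(C)[C@@H]1C[C@H](C[C@@]2(CC=O)C(=O)C=C3O[C@H](C)[C@@H](C)C(=O)C3=C2O)C1(C)C | intermediate
21 | (2R,3R,6R)-6-{[(1R,3S)-2,2-dimethyl-3-(prop-1-en-2-yl)cyclobutyl]methyl}-5-hydroxy-2,3-dimethyl-6-(3-methylbut-2-en-1-yl)-2,3-dihydro-4H-chromene-4,7(6H)-dione | C=C(C)[C@@H]1C[C@H](C[C@@]2(CC=C(C)C)C(=O)C=C3O[C@H](C)[C@@H](C)C(=O)C3=C2O)C1(C)C | intermediate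
22 | (E)-cinnamaldehyde | O=C/C=C/c1ccccc1 | starting material
23 | (3S)-3-[(2R,3R,6R)-6-{[(1R,3S)-2,2-dimethyl-3-(prop-1-en-2-yl)cyclobutyl]methyl}-5-hydroxy-2,3-dimethyl-6-(3-methylbut-2-en-1-yl)-4,7-dioxo-3,4,6,7-tetrahydro-2H-chromen-8-yl]-3-phenylpropanal | C=C(C)[C@@H]1C[C@H](C[C@@]2(CC=C(C)C)C(=O)C([C@@H](CC=O)c3ccccc3)=C3O[C@H](C)[C@@H](C)C(=O)C3=C2O)C1(C)C | intermediate
24 | (3S)-3-[(2R,3R,6R)-6-{[(1R,3S)-2,2-dimethyl-3-(prop-1-en-2-yl)cyclobutyl]methyl}-5-hydroxy-2,3-dimethyl-6-(3-methylbut-2-en-1-yl)-4,7-dioxo-3,4,6,7-tetrahydro-2H-chromen-8-yl]-3-phenylpropanoic acid (CNP0103716.3) | C=C(C)[C@@H]1C[C@H](C[C@@]2(CC=C(C)C)C(=O)C([C@@H](CC(=O)O)c3ccccc3)=C3O[C@H](C)[C@@H](C)C(=O)C3=C2O)C1(C)C | target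

**Totals.** 16 steps in all. Longest linear sequence: 10 steps (steps 7 to 12, then 13 to 16).

**Steps most likely to fail**

1. Step 13. The hindered tetrasubstituted enolate may be acylated on oxygen instead of carbon, may be quenched by proton transfer from the acidic CH2 of 17, or may show poor facial selectivity, and the ring closure may stall. The fallback sets out from 8 and 17 and returns at 20. The potassium enolate of 8 (KN(SiMe3)2, THF/DMPU) is deliberately O-acylated by 17 to the ketene acetal ester F1. A 4-pyrrolidinopyridine-catalysed Steglich-type O-to-C acyl shift, again anti to the menthyloxy group, then gives 18. Separate treatment of 18 with LiN(SiMe3)2 effects the Dieckmann closure through 19, and acidic work-up gives 20.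

2. Step 6. SN2 displacement at the β-branched, neopentyl-like iodide 5 may be too slow, so that the lactone enolate self-condenses or decomposes first. The fallback sets out from 4 and 7 and returns at 8. Alcohol 4 is oxidised with Dess–Martin periodinane to the aldehyde F2. The lithium enolate of 7 adds to F2 at −78 °C (aldol) to give the β-hydroxy lactone F3. Burgess dehydration gives the (E)-alkylidene lactone F4, and chemoselective 1,4-reduction with [(Ph3P)CuH]6 gives 8 as a C-3 epimer mixture, which is immaterial for step 13.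

3. Step 15. The hindered, strongly acidic carbon acid may add slowly or reversibly to the iminium ion, and catalyst control may be eroded by the neighbouring quaternary centre (mismatched facial selectivity). The fallback sets out from 21 and 22 and returns at 24, replacing steps 15 and 16. Oxidative N-heterocyclic carbene catalysis (chiral aminoindanol-derived triazolium salt of the appropriate hand, DBU, 3,3′,5,5′-tetra-tert-butyldiphenoquinone) converts 22 into the α,β-unsaturated acyl azolium. C-8 of 21 adds to it and the C-7 oxygen lactonises to the 4-phenyl-3,4-dihydropyran-2-one F5, already at the acid oxidation level. LiOH in THF/H2O opens this enol lactone to 24.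

**Further compounds**

F1 | step 13 | (2R)-4-{[(1R,3S)-2,2-dimethyl-3-(prop-1-en-2-yl)cyclobutyl]methyl}-2-(l-menthyloxy)-2,3-dihydrofuran-5-yl [(2R,3R)-2,3-dimethyl-4-oxo-3,4-dihydro-2H-pyran-6-yl]acetate (O-acyl ketene acetal isomer of 18) | CC(C)[C@@H]1CC[C@@H](C)C[C@H]1O[C@H]1CC(C[C@H]2C[C@@H](C(C)=C)C2(C)C)=C(OC(=O)CC2=CC(=O)[C@H](C)[C@@H](C)O2)O1
F2 | step 6 | (1S,3S)-2,2-dimethyl-3-(prop-1-en-2-yl)cyclobutane-1-carbaldehyde | C=C(C)[C@@H]1C[C@H](C=O)C1(C)C
F3 | step 6 | (5R)-3-{hydroxy[(1S,3S)-2,2-dimethyl-3-(prop-1-en-2-yl)cyclobutyl]methyl}-5-(l-menthyloxy)oxolan-2-one (epimer mixture at C-3 and the carbinol carbon) | CC(C)[C@@H]1CC[C@@H](C)C[C@H]1O[C@H]1CC(C(O)[C@H]2C[C@@H](C(C)=C)C2(C)C)C(=O)O1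
F4 | step 6 | (3E,5R)-3-{[(1R,3S)-2,2-dimethyl-3-(prop-1-en-2-yl)cyclobutyl]methylidene}-5-(l-menthyloxy)oxolan-2-one | CC(C)[C@@H]1CC[C@@H](C)C[C@H]1O[C@H]1C/C(=C\[C@H]2C[C@@H](C(C)=C)C2(C)C)C(=O)O1
F5 | step 15 | enol lactone of 24 between the carboxyl group and the C-7 oxygen ((4S)-4-phenyl-3,4-dihydropyran-2-one fused at C-7/C-8) | C=C(C)[C@@H]1C[C@H](C[C@]2(CC=C(C)C)C(=O)C3=C(O[C@H](C)[C@@H](C)C3=O)C4=C2OC(=O)C[C@H]4c5ccccc5)C1(C)C
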